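**Plan**
- Retrosynthetic cuts, in order: O1–C2 of the flavanone; C4a–C5 of its ring A; the bond between the cinnamoyl carbonyl and the triketide chain; the Cα=Cβ alkene; the 3'–3''' biaryl bond; the flavone pyranone ring.
- Enabling feature: flavanone ring A (C4a, C5, C6, C7, C8, C8a) is a phloroglucinol with oxygen on C5, C7 and C8a and the C4 acyl carbon on C4a. This is the pattern formed when C6 of a cinnamoyl-capped 3,5,7-triketo ester closes onto its own ester carbon.
- Forward order: flavone rings first (2'-hydroxychalcone, I2/DMSO), biaryl by Suzuki coupling, two-carbon extension by HWE, triketide chain by trianion acylation, ring A by Claisen cyclisation, debenzylation, and the flavanone heterocycle last.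
- Stereochemistry: the only stereocentre, C2 (S), is set in the final step by chalcone isomerase acting on the free 2',4',6'-trihydroxychalcone; no step follows it.

Key step: step 9

Assumption: the [C@@H] centre is read as 2S, the configuration type I chalcone isomerase delivers; the enzyme (heterologously expressed, used as catalyst) is assumed to tolerate the 3-aryl group on ring B.
Assumption: methyl 3,5-dioxohexanoate, LDA solution and Mg(OMe)2 solution in methanol are purchased.

**Step 1**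
Reactants: 1 2,4,6-trihydroxyacetophenone
Product: 2 1-[2,4-bis(benzyloxy)-6-hydroxyphenyl]ethan-1-one
Conditions: BnBr (2.1 equiv), K2CO3, acetone, reflux
Reagents that add atoms: benzyl bromide, BrCc1ccccc1
Why: Williamson etherification in which the hydroxyl hydrogen-bonded to the acetyl carbonyl is the least nucleophilic and should stay free with two equivalents of halide.

**Step 2**
Reactants: 3 3-bromo-4-hydroxybenzaldehyde
Product: 4 4-(benzyloxy)-3-bromobenzaldehyde
Conditions: BnBr, K2CO3, DMF, 60 °C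
Reagents that add atoms: benzyl bromide, BrCc1ccccc1
Why: Williamson etherification of a single acidic phenol; the aldehyde and aryl bromide are inert.

**Step 3**
Reactants: 2 1-[2,4-bis(benzyloxy)-6-hydroxyphenyl]ethan-1-one; 4 4-(benzyloxy)-3-bromobenzaldehyde
Product: 5 (2E)-1-[2,4-bis(benzyloxy)-6-hydroxyphenyl]-3-[4-(benzyloxy)-3-bromophenyl]prop-2-en-1-one
Conditions: KOH (50% aq.), EtOH–THF, rt
Reagents that add atoms: none
Why: Claisen–Schmidt condensation of a methyl ketone with a non-enolisable aldehyde, the E1cB dehydration giving the E-enone.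

**Step 4**
Reactants: 5 (2E)-1-[2,4-bis(benzyloxy)-6-hydroxyphenyl]-3-[4-(benzyloxy)-3-bromophenyl]prop-2-en-1-one
Product: 6 5,7-bis(benzyloxy)-2-[4-(benzyloxy)-3-bromophenyl]-4H-chromen-4-one
Conditions: I2 (10 mol %), DMSO, 130 °C
Reagents that add atoms: none
Why: Iodine/DMSO oxidative cyclisation of a 2'-hydroxychalcone (oxa-Michael closure, iodination, loss of HI, DMSO as terminal oxidant), which benzyl ethers and the aryl bromide should survive.

**Step 5**
Reactants: 4 4-(benzyloxy)-3-bromobenzaldehyde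
Product: 7 4-(benzyloxy)-3-(4,4,5,5-tetramethyl-1,3,2-dioxaborolan-2-yl)benzaldehyde
Conditions: B2pin2, Pd(dppf)Cl2 (3 mol %), KOAc, 1,4-dioxane, 85 °C
Reagents that add atoms: bis(pinacolato)diboron, CC1(C)OB(OC1(C)C)B1OC(C)(C)C(C)(C)O1
Why: Miyaura borylation of an aryl bromide; the weak acetate base leaves the aldehyde alone and avoids homocoupling.

**Step 6**
Reactants: 6 5,7-bis(benzyloxy)-2-[4-(benzyloxy)-3-bromophenyl]-4H-chromen-4-one; 7 4-(benzyloxy)-3-(4,4,5,5-tetramethyl-1,3,2-dioxaborolan-2-yl)benzaldehyde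
Product: 8 4-(benzyloxy)-3-{2-(benzyloxy)-5-[5,7-bis(benzyloxy)-4-oxo-4H-chromen-2-yl]phenyl}benzaldehyde
Conditions: Pd(dppf)Cl2 (5 mol %), K2CO3, 1,4-dioxane–H2O, 90 °C
Reagents that add atoms: none
Why: Suzuki–Miyaura coupling forming a 2,2'-dialkoxybiaryl with one ortho substituent on each partner, a hindrance level that standard catalysts handle.

**Step 7**
Reactants: 8 4-(benzyloxy)-3-{2-(benzyloxy)-5-[5,7-bis(benzyloxy)-4-oxo-4H-chromen-2-yl]phenyl}benzaldehyde; 9 diethyl {2-[methoxy(methyl)amino]-2-oxoethyl}phosphonate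
Product: 10 (2E)-3-[4-(benzyloxy)-3-{2-(benzyloxy)-5-[5,7-bis(benzyloxy)-4-oxo-4H-chromen-2-yl]phenyl}phenyl]-N-methoxy-N-methylprop-2-enamide
Conditions: NaH, THF, 0 °C to rt
Reagents that add atoms: none
Why: Horner–Wadsworth–Emmons olefination with a stabilised phosphonate, which should give the E-cinnamoyl Weinreb amide from the non-enolisable aldehyde.

**Step 8**
Reactants: 10 (2E)-3-[4-(benzyloxy)-3-{2-(benzyloxy)-5-[5,7-bis(benzyloxy)-4-oxo-4H-chromen-2-yl]phenyl}phenyl]-N-methoxy-N-methylprop-2-enamide; 11 methyl 3,5-dioxohexanoate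
Product: 13 methyl (8E)-9-[4-(benzyloxy)-3-{2-(benzyloxy)-5-[5,7-bis(benzyloxy)-4-oxo-4H-chromen-2-yl]phenyl}phenyl]-3,5,7-trioxonon-8-enoate, via trilithium 2,4,6-trianion 12 (not isolated)
Conditions: 11 (2.5 equiv), LDA (3.05 equiv per 11), THF, 0 °C; then 10, −78 to −20 °C; cold 1 M HCl to pH 3; carried on promptly
Reagents that add atoms: none
Why: Acylation of a β,δ-diketo ester trianion at its terminal C6 carbanion by a Weinreb amide, whose chelated tetrahedral adduct should prevent over-addition, while addition to the vinylogous-ester carbonyl of the flavone is reversible and unproductive.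

**Step 9**
Reactants: 13 methyl (8E)-9-[4-(benzyloxy)-3-{2-(benzyloxy)-5-[5,7-bis(benzyloxy)-4-oxo-4H-chromen-2-yl]phenyl}phenyl]-3,5,7-trioxonon-8-enoate
Product: 15 (2E)-3-[4-(benzyloxy)-3-{2-(benzyloxy)-5-[5,7-bis(benzyloxy)-4-oxo-4H-chromen-2-yl]phenyl}phenyl]-1-(2,4,6-trihydroxyphenyl)prop-2-en-1-one, via 2-acylcyclohexane-1,3,5-trione 14 (not isolated)
Conditions: Mg(OMe)2 (8 equiv), MeOH–THF, 0 to 45 °C, Ar; then ice-cold 0.5 M HCl to pH 3, EtOAc
Reagents that add atoms: none
Why: Magnesium holds the polyenolate of 13 in a folded chelate, the C6 carbanion adds to the ester carbonyl C1, methoxide leaves to give trione 14, and three enolisations aromatise it to the acylphloroglucinol. The closest known reaction is the Claisen (Dieckmann-type) cyclisation of 3,5,7-triketo esters to acylphloroglucinols, the laboratory counterpart of chalcone-synthase folding, which is known for the simple styryl triketo ester. Ring A closes in the 6-exo-trig mode (enolate carbon C6 onto the exocyclic ester C=O), and the new bond is C4a–C5 of the later flavanone. No stereocentre is formed. The step needs Claisen folding rather than aldol folding (C2 onto C7); C7 is a chelated enone carbonyl further deactivated by the para-benzyloxy group, and anhydrous methoxide keeps C1 as an ester, the better electrophile. In base the product remains the open chalcone phenolate, and the cold acidic quench should keep oxa-Michael closure from starting before the enzymatic step.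

**Step 10**
Reactants: 15 (2E)-3-[4-(benzyloxy)-3-{2-(benzyloxy)-5-[5,7-bis(benzyloxy)-4-oxo-4H-chromen-2-yl]phenyl}phenyl]-1-(2,4,6-trihydroxyphenyl)prop-2-en-1-one
Product: 16 (2E)-3-{3-[5-(5,7-dihydroxy-4-oxo-4H-chromen-2-yl)-2-hydroxyphenyl]-4-hydroxyphenyl}-1-(2,4,6-trihydroxyphenyl)prop-2-en-1-one
Conditions: BCl3 (12 equiv), pentamethylbenzene (12 equiv), CH2Cl2, −78 °C; MeOH/CHCl3 at −78 °C, then cold pH 5 buffer; reverse-phase chromatography (0.1% HCO2H)
Reagents that add atoms: none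
Why: Non-reductive Lewis-acid debenzylation of aryl benzyl ethers with a cation scavenger, which spares the enone and the flavone C2=C3 bond; O-borylation of the ring A hydroxyls should keep the chalcone open until the buffered quench.

**Step 11**
Reactants: 16 (2E)-3-{3-[5-(5,7-dihydroxy-4-oxo-4H-chromen-2-yl)-2-hydroxyphenyl]-4-hydroxyphenyl}-1-(2,4,6-trihydroxyphenyl)prop-2-en-1-one
Product: 17 (2S)-2-{3-[5-(5,7-dihydroxy-4-oxo-4H-chromen-2-yl)-2-hydroxyphenyl]-4-hydroxyphenyl}-5,7-dihydroxy-2,3-dihydro-4H-chromen-4-one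
Conditions: type I chalcone isomerase (recombinant), 50 mM K-phosphate pH 6.4, 5% DMSO, 20 °C, short contact; then pH 4, EtOAc
Reagents that add atoms: none
Why: Enzymatic intramolecular oxa-Michael addition of a 6'-hydroxychalcone, in which the active site delivers the 2'-phenolate to one face of the enone and sets C2 as S; the slightly acidic pH slows the uncatalysed racemic closure, and the two ortho hydroxyls of ring A are equivalent.

**Compound list**
1 | 2,4,6-trihydroxyacetophenone | CC(=O)c1c(O)cc(O)cc1O | starting material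
2 | 1-[2,4-bis(benzyloxy)-6-hydroxyphenyl]ethan-1-one | CC(=O)c1c(O)cc(OCc2ccccc2)cc1OCc1ccccc1 | intermediate
3 | 3-bromo-4-hydroxybenzaldehyde | O=Cc1ccc(O)c(Br)c1 | starting material
4 | 4-(benzyloxy)-3-bromobenzaldehyde | O=Cc1ccc(OCc2ccccc2)c(Br)c1 | intermediate
5 | (2E)-1-[2,4-bis(benzyloxy)-6-hydroxyphenyl]-3-[4-(benzyloxy)-3-bromophenyl]prop-2-en-1-one | O=C(/C=C/c1ccc(OCc2ccccc2)c(Br)c1)c1c(O)cc(OCc2ccccc2)cc1OCc1ccccc1 | intermediate
6 | 5,7-bis(benzyloxy)-2-[4-(benzyloxy)-3-bromophenyl]-4H-chromen-4-one | O=c1cc(-c2ccc(OCc3ccccc3)c(Br)c2)oc2cc(OCc3ccccc3)cc(OCc3ccccc3)c12 | intermediate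
7 | 4-(benzyloxy)-3-(4,4,5,5-tetramethyl-1,3,2-dioxaborolan-2-yl)benzaldehyde | O=Cc1ccc(OCc2ccccc2)c(B2OC(C)(C)C(C)(C)O2)c1 | intermediate
8 | 4-(benzyloxy)-3-{2-(benzyloxy)-5-[5,7-bis(benzyloxy)-4-oxo-4H-chromen-2-yl]phenyl}benzaldehyde | O=Cc1ccc(OCc2ccccc2)c(-c2cc(-c3cc(=O)c4c(OCc5ccccc5)cc(OCc5ccccc5)cc4o3)ccc2OCc2ccccc2)c1 | intermediate
9 | diethyl {2-[methoxy(methyl)amino]-2-oxoethyl}phosphonate | CCOP(=O)(CC(=O)N(C)OC)OCC | starting material
10 | (2E)-3-[4-(benzyloxy)-3-{2-(benzyloxy)-5-[5,7-bis(benzyloxy)-4-oxo-4H-chromen-2-yl]phenyl}phenyl]-N-methoxy-N-methylprop-2-enamide | CON(C)C(=O)/C=C/c1ccc(OCc2ccccc2)c(-c2cc(-c3cc(=O)c4c(OCc5ccccc5)cc(OCc5ccccc5)cc4o3)ccc2OCc2ccccc2)c1 | intermediate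
11 | methyl 3,5-dioxohexanoate | COC(=O)CC(=O)CC(C)=O | starting material
12 | trilithium 2,4,6-trianion of methyl 3,5-dioxohexanoate (formed in the flask) | [Li+].[Li+].[Li+].COC(=O)[CH-]C(=O)[CH-]C(=O)[CH2-] | intermediate
13 | methyl (8E)-9-[4-(benzyloxy)-3-{2-(benzyloxy)-5-[5,7-bis(benzyloxy)-4-oxo-4H-chromen-2-yl]phenyl}phenyl]-3,5,7-trioxonon-8-enoate | COC(=O)CC(=O)CC(=O)CC(=O)/C=C/c1ccc(OCc2ccccc2)c(-c2cc(-c3cc(=O)c4c(OCc5ccccc5)cc(OCc5ccccc5)cc4o3)ccc2OCc2ccccc2)c1 | intermediate
14 | 2-{(2E)-3-[4-(benzyloxy)-3-{2-(benzyloxy)-5-[5,7-bis(benzyloxy)-4-oxo-4H-chromen-2-yl]phenyl}phenyl]prop-2-enoyl}cyclohexane-1,3,5-trione (formed in the flask) | O=C1CC(=O)C(C(=O)/C=C/c2ccc(OCc3ccccc3)c(-c3cc(-c4cc(=O)c5c(OCc6ccccc6)cc(OCc6ccccc6)cc5o4)ccc3OCc3ccccc3)c2)C(=O)C1 | intermediate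
15 | (2E)-3-[4-(benzyloxy)-3-{2-(benzyloxy)-5-[5,7-bis(benzyloxy)-4-oxo-4H-chromen-2-yl]phenyl}phenyl]-1-(2,4,6-trihydroxyphenyl)prop-2-en-1-one | O=C(/C=C/c1ccc(OCc2ccccc2)c(-c2cc(-c3cc(=O)c4c(OCc5ccccc5)cc(OCc5ccccc5)cc4o3)ccc2OCc2ccccc2)c1)c1c(O)cc(O)cc1O | intermediate
16 | (2E)-3-{3-[5-(5,7-dihydroxy-4-oxo-4H-chromen-2-yl)-2-hydroxyphenyl]-4-hydroxyphenyl}-1-(2,4,6-trihydroxyphenyl)prop-2-en-1-one | O=C(/C=C/c1ccc(O)c(-c2cc(-c3cc(=O)c4c(O)cc(O)cc4o3)ccc2O)c1)c1c(O)cc(O)cc1O | intermediate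
17 | (2S)-2-{3-[5-(5,7-dihydroxy-4-oxo-4H-chromen-2-yl)-2-hydroxyphenyl]-4-hydroxyphenyl}-5,7-dihydroxy-2,3-dihydro-4H-chromen-4-one | O=C1C[C@@H](c2ccc(O)c(-c3cc(-c4cc(=O)c5c(O)cc(O)cc5o4)ccc3O)c2)Oc2cc(O)cc(O)c21 | target

**Totals**
Total step count: 11. Longest linear sequence: 9 steps (3 → 4 → 5 → 6 → 8 → 10 → 13 → 15 → 16 → 17; the branch from 1 is equally long).

**Steps most likely to fail**

Step 11. The enzyme may fail to bind a chalcone whose ring B carries a second flavonoid unit, or the uncatalysed closure may run alongside it and erode the enantiomeric purity. Fallback: starting from 16, the ring is closed without stereocontrol (NaOAc, EtOH, reflux) to the racemic flavanone F1. The enantiomers are then separated by preparative HPLC on an amylose tris(3,5-dimethylphenylcarbamate) phase with an acidified eluent, and the 2S enantiomer is assigned by ECD comparison with (2S)-naringenin. The route is rejoined at 17, with the stereochemistry coming from separation instead of catalysis.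

Step 9. Folding in the aldol sense (C2 onto C7, giving a stilbene-type resorcylate) or lactonisation to a pyranone may outrun the Claisen closure. Fallback: ring A is brought in preformed. Starting from 8 and 2, Claisen–Schmidt condensation under the conditions of step 3 should give the hexabenzyl 2'-hydroxychalcone F2. Its six benzyl ethers are then cleaved with BCl3/pentamethylbenzene as in step 10, and the route is rejoined at 16.

Step 10. Acid released during cleavage or quench may trigger oxa-Michael closure to racemic flavanone, the electron-poor benzyl ethers may cleave only on warming, or benzyl cations may be captured by the phloroglucinol ring. Fallback: the debenzylation is moved forward to a compound with no acid-sensitive chalcone. Starting from 10, BCl3/pentamethylbenzene should give the tetraphenol Weinreb amide F3. TBSCl/imidazole in DMF should then give the tris-silyl ether F4, with the chelated flavone 5-OH left free. Acylation of trianion 12 with F4 (one extra equivalent of base for the 5-OH) should give the silylated triketo ester F5. Mg(OMe)2 in methanol should then bring about the Claisen cyclisation and, on continued warming, methanolysis of the aryl silyl ethers in the same flask, so that the route is rejoined at 16.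

**Further compounds**
F1 | step 11 | racemic 2-{3-[5-(5,7-dihydroxy-4-oxo-4H-chromen-2-yl)-2-hydroxyphenyl]-4-hydroxyphenyl}-5,7-dihydroxy-2,3-dihydro-4H-chromen-4-one | O=C1CC(c2ccc(O)c(-c3cc(-c4cc(=O)c5c(O)cc(O)cc5o4)ccc3O)c2)Oc2cc(O)cc(O)c21
F2 | step 9 | (2E)-1-[2,4-bis(benzyloxy)-6-hydroxyphenyl]-3-[4-(benzyloxy)-3-{2-(benzyloxy)-5-[5,7-bis(benzyloxy)-4-oxo-4H-chromen-2-yl]phenyl}phenyl]prop-2-en-1-one | O=C(/C=C/c1ccc(OCc2ccccc2)c(-c2cc(-c3cc(=O)c4c(OCc5ccccc5)cc(OCc5ccccc5)cc4o3)ccc2OCc2ccccc2)c1)c1c(O)cc(OCc2ccccc2)cc1OCc1ccccc1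
F3 | step 10 | (2E)-3-{3-[5-(5,7-dihydroxy-4-oxo-4H-chromen-2-yl)-2-hydroxyphenyl]-4-hydroxyphenyl}-N-methoxy-N-methylprop-2-enamide | CON(C)C(=O)/C=C/c1ccc(O)c(-c2cc(-c3cc(=O)c4c(O)cc(O)cc4o3)ccc2O)c1
F4 | step 10 | (2E)-3-[4-(tert-butyldimethylsilyloxy)-3-{2-(tert-butyldimethylsilyloxy)-5-[7-(tert-butyldimethylsilyloxy)-5-hydroxy-4-oxo-4H-chromen-2-yl]phenyl}phenyl]-N-methoxy-N-methylprop-2-enamide | CON(C)C(=O)/C=C/c1ccc(O[Si](C)(C)C(C)(C)C)c(-c2cc(-c3cc(=O)c4c(O)cc(O[Si](C)(C)C(C)(C)C)cc4o3)ccc2O[Si](C)(C)C(C)(C)C)c1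
F5 | step 10 | methyl (8E)-9-[4-(tert-butyldimethylsilyloxy)-3-{2-(tert-butyldimethylsilyloxy)-5-[7-(tert-butyldimethylsilyloxy)-5-hydroxy-4-oxo-4H-chromen-2-yl]phenyl}phenyl]-3,5,7-trioxonon-8-enoate | COC(=O)CC(=O)CC(=O)CC(=O)/C=C/c1ccc(O[Si](C)(C)C(C)(C)C)c(-c2cc(-c3cc(=O)c4c(O)cc(O[Si](C)(C)C(C)(C)C)cc4o3)ccc2O[Si](C)(C)C(C)(C)C)c1
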